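**Plan**

- Retrosynthesis: the lactone C16–O bond and the C19 acetate are taken off first (2-methylene-1,4-diol mask). The cuts that follow are the ring bond C9–C10, then C10–C11, C15=C17/C15–C16, C1–C2, C7–C8 and the C6=C7 alkene of geranyl acetate.
- Enabling feature: in the 14-membered carbocycle, C9–C10 is the one single bond flanked by two alkenes (the C7=C8–C9–C10–C11=C12 1,5-diene), and both carbons are primary allylic CH2 groups. It can therefore be made by reductive head-to-head union of two allylic bromides.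
- Forward: geranyl acetate gives the C2–C9 enal 11 (Baylis–Hillman reaction at C7). An Evans aldol with hexynoyl imide 15 joins C1–C2. The acyl carbon becomes C15(=C17H2)–C16H2OPMB, carboalumination adds C10, step 18 closes the carbocycle and step 22 closes the γ-lactone.
- Stereochemistry: C1/C2 (cis ring fusion) come from the Evans syn-aldol with (R)-4-benzyl-2-oxazolidinone. C3=C4 is inherited from geranyl acetate, C7=C8 comes from the SN2′ bromination of the Baylis–Hillman adduct, and C11=C12 from syn-carboalumination.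

Key step: step 18

Remark: cembrane numbering is used throughout (C1 ring-fusion CH bearing C15, C2 the O–CH, C16 lactone carbonyl, C17 exocyclic CH2, C19 the oxygenated carbon on C8); adduct 5 is carried as the racemate because its carbinol centre is erased in step 3. TBS = tert-butyldimethylsilyl, PMB = 4-methoxybenzyl.

**Route**

Step 1
Reactants: 1 geranyl acetate
Product: 3 (2E)-3-methyl-6-oxohex-2-en-1-yl acetate, via ozonide 2 (not isolated)
Conditions: O3 (1 equiv), CH2Cl2, −78 °C; PPh3, −78 °C → rt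
Reagents that add atoms: ozone O=[O+][O-]
Why: Chemoselective ozonolysis, in which the distal trisubstituted alkene is more electron-rich than the one deactivated by the allylic acetate, so one equivalent of ozone should cleave only C6=C7 of the geranyl chain and reductive work-up of the ozonide gives the aldehyde.

Step 2
Reactants: 3 (2E)-3-methyl-6-oxohex-2-en-1-yl acetate; 4 tert-butyl acrylate
Product: 5 tert-butyl (6E)-8-acetoxy-3-hydroxy-6-methyl-2-methylideneoct-6-enoate (racemic)
Conditions: quinuclidine (0.3 equiv), MeOH (0.75 equiv), neat in 4 (3 equiv), rt, several days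
Reagents that add atoms: none
Why: Morita–Baylis–Hillman reaction of an unhindered aliphatic aldehyde builds the C7–C8 bond, and the tert-butyl ester (the later C9) is chosen because it should resist the organometallic reagents of steps 10–14.

Step 3
Reactants: 5 tert-butyl (6E)-8-acetoxy-3-hydroxy-6-methyl-2-methylideneoct-6-enoate
Product: 6 tert-butyl (2Z,6E)-8-acetoxy-2-(bromomethyl)-6-methylocta-2,6-dienoate
Conditions: NBS, Me2S, CH2Cl2, 0 °C → rt
Reagents that add atoms: N-bromosuccinimide O=C1CCC(=O)N1Br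
Why: Corey–Kim-type activation of the Baylis–Hillman alcohol followed by SN2′ attack of bromide at the terminal CH2 gives the conjugated trisubstituted alkene with the ester trans to the C6 chain (A1,3 strain), which fixes the C7=C8 geometry (ester carbon = C9 trans to C6, CH2Br = C19 cis to C6).

Step 4
Reactants: 6 tert-butyl (2Z,6E)-8-acetoxy-2-(bromomethyl)-6-methylocta-2,6-dienoate
Product: 8 tert-butyl (2E,6E)-8-acetoxy-2-(hydroxymethyl)-6-methylocta-2,6-dienoate, via formate ester 7 (not isolated)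
Conditions: HCO2Na, DMF, rt; then MeOH, NaHCO3, rt
Reagents that add atoms: sodium formate [Na+].[O-]C=O
Why: Carboxylate SN2 displacement at the primary allylic bromide (as known for acetate with Baylis–Hillman bromides) keeps the alkene geometry, and the formate is then methanolysed far faster than the C2 acetate, which leaves only the C19 hydroxyl free.

Step 5
Reactants: 8 tert-butyl (2E,6E)-8-acetoxy-2-(hydroxymethyl)-6-methylocta-2,6-dienoate
Product: 9 tert-butyl (2E,6E)-8-acetoxy-2-(TBS-oxymethyl)-6-methylocta-2,6-dienoate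
Conditions: TBSCl, imidazole, DMF, 0 °C → rt
Reagents that add atoms: tert-butyldimethylsilyl chloride CC(C)(C)[Si](C)(C)Cl
Why: Standard silylation of a primary alcohol under non-acidic, non-nucleophilic conditions protects the C19 oxygen with a group that Ni(0) cannot ionise.

Step 6
Reactants: 9 tert-butyl (2E,6E)-8-acetoxy-2-(TBS-oxymethyl)-6-methylocta-2,6-dienoate
Product: 10 tert-butyl (2E,6E)-8-hydroxy-2-(TBS-oxymethyl)-6-methylocta-2,6-dienoate
Conditions: K2CO3 (cat.), MeOH, 0 °C
Reagents that add atoms: none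
Why: Base-catalysed transesterification removes the primary allylic acetate, while the tert-butyl ester and the silyl ether are inert to methanolic carbonate at 0 °C.

Step 7
Reactants: 10 tert-butyl (2E,6E)-8-hydroxy-2-(TBS-oxymethyl)-6-methylocta-2,6-dienoate
Product: 11 tert-butyl (2E,6E)-2-(TBS-oxymethyl)-6-methyl-8-oxoocta-2,6-dienoate
Conditions: MnO2, CH2Cl2, rt
Reagents that add atoms: none
Why: Manganese dioxide oxidation of a primary allylic alcohol gives the C2 enal without E/Z isomerisation of C3=C4.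

Step 8
Reactants: 12 hex-5-ynoic acid; 13 (R)-4-benzyl-2-oxazolidinone
Product: 15 (4R)-4-benzyl-3-(hex-5-ynoyl)-1,3-oxazolidin-2-one, via mixed anhydride 14 (not isolated)
Conditions: PivCl, Et3N, THF, −20 °C; then 13, LiCl, rt
Reagents that add atoms: none
Why: N-Acylation of the oxazolidinone through the mixed pivalic anhydride with LiCl/Et3N is a standard route to Evans imides and tolerates the terminal alkyne.

Step 9
Reactants: 15 (4R)-4-benzyl-3-(hex-5-ynoyl)-1,3-oxazolidin-2-one; 11 tert-butyl (2E,6E)-2-(TBS-oxymethyl)-6-methyl-8-oxoocta-2,6-dienoate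
Product: 18 syn-aldol adduct (1R,2S) of imide 15 on enal 11, via boron enolate 16 (not isolated), via boron aldolate 17 (not isolated)
Conditions: 15, Bu2BOTf, Et3N, CH2Cl2, −78 → 0 °C; 11, −78 → 0 °C; pH 7 buffer, MeOH, H2O2, 0 °C
Reagents that add atoms: none
Why: Evans syn-aldol reaction, in which the Z-boron enolate reacts through a Zimmerman–Traxler chair on the enolate face away from the benzyl group of the (R)-auxiliary and so sets C1 and C2 together as the syn diad (C1 is R here and becomes S by priority change once C15 is no longer a carbonyl; C2 is S).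

Step 10
Reactants: 18 syn-aldol adduct (1R,2S)
Product: 19 (1R,2S) β-hydroxy Weinreb amide
Conditions: MeNHOMe·HCl, Me3Al, THF, −15 → 0 °C
Reagents that add atoms: N,O-dimethylhydroxylamine hydrochloride CNOC.Cl
Why: Aluminium-amide transamidation of an Evans aldol adduct is activated by chelation to the free β-hydroxyl, so the imide carbonyl is attacked selectively, the auxiliary is released and the tert-butyl ester is left alone.

Step 11
Reactants: 19 (1R,2S) β-hydroxy Weinreb amide
Product: 20 (1R,2S) C2-OTBS Weinreb amide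
Conditions: TBSOTf, 2,6-lutidine, CH2Cl2, −78 °C
Reagents that add atoms: tert-butyldimethylsilyl triflate CC(C)(C)[Si](C)(C)OS(=O)(=O)C(F)(F)F
Why: Silyl triflate/lutidine silylation of a hindered secondary allylic alcohol is fast at −78 °C, where the tert-butyl ester is not cleaved, and it blocks retro-aldol and elimination pathways in the following steps.

Step 12
Reactants: 21 (tributylstannyl)methanol
Product: 22 tributyl{[(4-methoxybenzyl)oxy]methyl}stannane
Conditions: NaH, PMBCl, Bu4NI (cat.), THF/DMF, 0 °C → rt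
Reagents that add atoms: 4-methoxybenzyl chloride COc1ccc(CCl)cc1
Why: Williamson etherification of the stannylmethanol alkoxide with a benzylic chloride gives the precursor of the α-alkoxymethyl anion that will supply C16 with its oxygen already protected.

Step 13
Reactants: 20 (1R,2S) C2-OTBS Weinreb amide; 22 tributyl{[(4-methoxybenzyl)oxy]methyl}stannane
Product: 23 (1R,2S) C15 ketone bearing C16H2OPMB
Conditions: 22 (2.5 equiv), n-BuLi, THF, −78 °C; then 20, −78 °C; aq. NH4Cl
Reagents that add atoms: none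
Why: Tin–lithium exchange gives the α-alkoxymethyllithium, which adds once to the Weinreb amide (stable chelated adduct, ketone released only on work-up) to form C15–C16; one equivalent is consumed by the alkyne C–H and the hindered tert-butyl enoate should react much more slowly at −78 °C.

Step 14
Reactants: 23 (1R,2S) C15 ketone bearing C16H2OPMB
Product: 24 (1S,2S) C15=C17 methylene compound (tert-butyl ester and terminal alkyne)
Conditions: Ph3PCH3Br, KHMDS, THF, 0 °C; then 23, −78 → 0 °C
Reagents that add atoms: methyltriphenylphosphonium bromide C[P+](c1ccccc1)(c1ccccc1)c1ccccc1.[Br-]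
Why: Wittig methylenation of the electrophilic α-alkoxy ketone installs the exocyclic C15=C17 alkene, and a salt-free ylide at low temperature should limit enolisation toward C1.

Step 15
Reactants: 24 (1S,2S) C15=C17 methylene compound
Product: 25 (1S,2S) C9 allylic alcohol with terminal alkyne
Conditions: DIBAL-H, CH2Cl2, −78 → 0 °C; Rochelle salt
Reagents that add atoms: none
Why: DIBAL 1,2-reduction of the α,β-unsaturated tert-butyl ester gives the C9 allylic alcohol with the C7=C8 geometry unchanged, and the alkyne, silyl ethers and PMB ether are inert at this temperature.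

Step 16
Reactants: 25 (1S,2S) C9 allylic alcohol with terminal alkyne
Product: 27 (1S,2S) C9,C10 diol, via alkenylalane 26 (not isolated)
Conditions: Me3Al, Cp2ZrCl2, CH2Cl2, 0 °C → rt; evaporate; n-BuLi, THF, −78 °C; (CH2O)n, rt
Reagents that add atoms: trimethylaluminium C[Al](C)C; formaldehyde (as paraformaldehyde) C=O
Why: Negishi zirconium-catalysed carboalumination adds methyl (to C12) and aluminium (to C11) syn across the terminal alkyne, and the derived alanate is hydroxymethylated with retention, so C13 and the new C10 end up trans (11E).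

Step 17
Reactants: 27 (1S,2S) C9,C10 diol
Product: 29 (1S,2S) C9,C10 bis(allylic bromide), via bis-mesylate 28 (not isolated)
Conditions: MsCl, Et3N, THF, −40 °C; then LiBr, THF, 0 °C
Reagents that add atoms: lithium bromide [Li+].[Br-]
Why: Mesylation followed by SN2 displacement with bromide converts both primary allylic alcohols into bromides without allylic transposition or E/Z change, and the silyl and PMB ethers survive.

Step 18
Reactants: 29 (1S,2S) C9,C10 bis(allylic bromide)
Product: 30 (1S,2S,3E,7Z,11E)-2,19-bis(TBS-oxy)-16-(PMB-oxy)cembra-3,7,11,15(17)-tetraene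
Conditions: Ni(CO)4 (excess), NMP, 50 °C, slow addition of 29 by syringe pump (final ≤ 0.005 M), Ar
Reagents that add atoms: none
Why: Ni(0) inserts into one allylic C–Br bond with loss of CO to give an η3-allylnickel bromide, which in the polar solvent engages the second allylic bromide (through a bis-allylnickel species) and reductively eliminates the C9–C10 bond between the two unsubstituted CH2 termini. The closest known reaction type is the nickel carbonyl cyclisation of α,ω-bis(allylic bromides) to 12-, 14- and 18-membered 1,5-dienes, terpenoid rings included. The 14-membered carbocycle closes by end-to-end (head-to-head) allyl–allyl coupling within one molecule, a macrocyclisation that slow addition at high dilution favours over oligomerisation. No stereocentre is formed, and C1/C2 lie far from the reacting termini. The step needs head-to-head regiochemistry and the ring-trans arrangement at C7=C8 and C11=C12: coupling at the primary termini is sterically preferred, the branched alternatives at C7 or C12 would give strained 12-membered rings with a congested centre, and any syn/anti equilibration of the allylnickel termini is expected to funnel to the less strained all-trans macrocycle. Only silyl and PMB ethers are present, so Ni(0) meets no other ionisable allylic group and no carbonyl.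

Step 19
Reactants: 30 protected macrocycle
Product: 31 (1S,2S,3E,7Z,11E)-16-(PMB-oxy)cembra-3,7,11,15(17)-tetraene-2,19-diol
Conditions: TBAF, THF, 0 °C → rt
Reagents that add atoms: none
Why: Fluoride desilylation removes both TBS ethers (C2 and C19), and the PMB ether at C16 is untouched.

Step 20
Reactants: 31 C2,C19 diol
Product: 32 (1S,2S,3E,7Z,11E)-19-acetoxy-16-(PMB-oxy)cembra-3,7,11,15(17)-tetraen-2-ol
Conditions: AcCl (1.05 equiv), 2,4,6-collidine, CH2Cl2, −78 °C
Reagents that add atoms: acetyl chloride CC(=O)Cl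
Why: Acylation with acetyl chloride/collidine at low temperature is selective for a primary over a hindered secondary alcohol, so only the C19 hydroxyl should be acetylated.

Step 21
Reactants: 32 C19 acetate
Product: 33 (1S,2S,3E,7Z,11E)-19-acetoxycembra-3,7,11,15(17)-tetraene-2,16-diol
Conditions: DDQ, CH2Cl2/pH 7 buffer, 0 °C
Reagents that add atoms: none
Why: Oxidative PMB cleavage with DDQ (hydride abstraction, then hydrolysis of the oxocarbenium ion) frees the C16 hydroxyl and tolerates the acetate and the isolated alkenes.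

Step 22
Reactants: 33 2-methylene-1,4-diol
Product: 36 target (1S,2S,3E,7Z,11E)-19-acetoxycembra-3,7,11,15(17)-tetraen-16,2-olide, via hydroxy enal 34 (not isolated), via lactol 35 (not isolated)
Conditions: TEMPO (cat.), PhI(OAc)2, CH2Cl2, rt
Reagents that add atoms: none
Why: TEMPO/PhI(OAc)2 oxidative lactonisation oxidises the primary allylic C16 alcohol in preference to the secondary C2 alcohol, the hydroxy enal closes 5-exo-trig onto the C2 hydroxyl, and the lactol is oxidised on to the α-methylene γ-lactone; the cis ring fusion follows from the C1/C2 syn diad.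

**Compound list**

1 | geranyl acetate, (2E)-3,7-dimethylocta-2,6-dien-1-yl acetate | CC(C)=CCC/C(C)=C/COC(C)=O | starting material
2 | 6,7-ozonide of geranyl acetate (1,2,4-trioxolane, formed in situ) | CC1(C)OOC(CC/C(C)=C/COC(C)=O)O1 | intermediate
3 | (2E)-3-methyl-6-oxohex-2-en-1-yl acetate | O=CCC/C(C)=C/COC(C)=O | intermediate
4 | tert-butyl acrylate | C=CC(=O)OC(C)(C)C | starting material
5 | tert-butyl (6E)-8-acetoxy-3-hydroxy-6-methyl-2-methylideneoct-6-enoate (racemic) | C=C(C(=O)OC(C)(C)C)C(O)CC/C(C)=C/COC(C)=O | intermediate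
6 | tert-butyl (2Z,6E)-8-acetoxy-2-(bromomethyl)-6-methylocta-2,6-dienoate | CC(C)(C)OC(=O)/C(CBr)=C/CC/C(C)=C/COC(C)=O | intermediate
7 | tert-butyl (2E,6E)-8-acetoxy-2-[(formyloxy)methyl]-6-methylocta-2,6-dienoate (formed in situ) | CC(C)(C)OC(=O)/C(COC=O)=C/CC/C(C)=C/COC(C)=O | intermediate
8 | tert-butyl (2E,6E)-8-acetoxy-2-(hydroxymethyl)-6-methylocta-2,6-dienoate | CC(C)(C)OC(=O)/C(CO)=C/CC/C(C)=C/COC(C)=O | intermediate
9 | tert-butyl (2E,6E)-8-acetoxy-2-(TBS-oxymethyl)-6-methylocta-2,6-dienoate | CC(C)(C)OC(=O)/C(CO[Si](C)(C)C(C)(C)C)=C/CC/C(C)=C/COC(C)=O | intermediate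
10 | tert-butyl (2E,6E)-8-hydroxy-2-(TBS-oxymethyl)-6-methylocta-2,6-dienoate | CC(C)(C)OC(=O)/C(CO[Si](C)(C)C(C)(C)C)=C/CC/C(C)=C/CO | intermediate
11 | tert-butyl (2E,6E)-2-(TBS-oxymethyl)-6-methyl-8-oxoocta-2,6-dienoate (C2–C9 enal, C19 OTBS) | CC(C)(C)OC(=O)/C(CO[Si](C)(C)C(C)(C)C)=C/CC/C(C)=C/C=O | intermediate
12 | hex-5-ynoic acid | C#CCCCC(=O)O | starting material
13 | (R)-4-benzyl-2-oxazolidinone | O=C1N[C@H](Cc2ccccc2)CO1 | starting material
14 | hex-5-ynoic pivalic anhydride (formed in situ) | C#CCCCC(=O)OC(=O)C(C)(C)C | intermediate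
15 | (4R)-4-benzyl-3-(hex-5-ynoyl)-1,3-oxazolidin-2-one | C#CCCCC(=O)N1[C@H](Cc2ccccc2)COC1=O | intermediate
16 | dibutylboron (Z)-enolate of imide 15 (formed in situ) | CCCCB(CCCC)O/C(=C\CCC#C)N1[C@H](Cc2ccccc2)COC1=O | intermediate
17 | O-dibutylboryl aldolate of 18 (formed in situ) | CC(C)(C)OC(=O)/C(CO[Si](C)(C)C(C)(C)C)=C/CC/C(C)=C/[C@H](OB(CCCC)CCCC)[C@H](C(=O)N1[C@H](Cc2ccccc2)COC1=O)CCC#C | intermediate
18 | syn-aldol adduct, tert-butyl (2E,6E,8S,9R)-9-{[(4R)-4-benzyl-2-oxo-1,3-oxazolidin-3-yl]carbonyl}-8-hydroxy-2-(TBS-oxymethyl)-6-methyltrideca-2,6-dien-12-ynoate (cembrane 1R,2S) | CC(C)(C)OC(=O)/C(CO[Si](C)(C)C(C)(C)C)=C/CC/C(C)=C/[C@H](O)[C@H](C(=O)N1[C@H](Cc2ccccc2)COC1=O)CCC#C | intermediate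
19 | tert-butyl (2E,6E,8S,9R)-8-hydroxy-9-[methoxy(methyl)carbamoyl]-2-(TBS-oxymethyl)-6-methyltrideca-2,6-dien-12-ynoate | CC(C)(C)OC(=O)/C(CO[Si](C)(C)C(C)(C)C)=C/CC/C(C)=C/[C@H](O)[C@H](C(=O)N(C)OC)CCC#C | intermediate
20 | tert-butyl (2E,6E,8S,9R)-8-(TBS-oxy)-9-[methoxy(methyl)carbamoyl]-2-(TBS-oxymethyl)-6-methyltrideca-2,6-dien-12-ynoate | CC(C)(C)OC(=O)/C(CO[Si](C)(C)C(C)(C)C)=C/CC/C(C)=C/[C@H](O[Si](C)(C)C(C)(C)C)[C@H](C(=O)N(C)OC)CCC#C | intermediate
21 | (tributylstannyl)methanol | CCCC[Sn](CCCC)(CCCC)CO | starting material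
22 | tributyl{[(4-methoxybenzyl)oxy]methyl}stannane | CCCC[Sn](CCCC)(CCCC)COCc1ccc(OC)cc1 | intermediate
23 | tert-butyl (2E,6E,8S,9R)-8-(TBS-oxy)-9-[(4-methoxybenzyloxy)acetyl]-2-(TBS-oxymethyl)-6-methyltrideca-2,6-dien-12-ynoate (C15 ketone) | CC(C)(C)OC(=O)/C(CO[Si](C)(C)C(C)(C)C)=C/CC/C(C)=C/[C@H](O[Si](C)(C)C(C)(C)C)[C@H](C(=O)COCc1ccc(OC)cc1)CCC#C | intermediate
24 | tert-butyl (2E,6E,8S,9S)-8-(TBS-oxy)-9-[3-(4-methoxybenzyloxy)prop-1-en-2-yl]-2-(TBS-oxymethyl)-6-methyltrideca-2,6-dien-12-ynoate | CC(C)(C)OC(=O)/C(CO[Si](C)(C)C(C)(C)C)=C/CC/C(C)=C/[C@H](O[Si](C)(C)C(C)(C)C)[C@H](C(=C)COCc1ccc(OC)cc1)CCC#C | intermediate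
25 | (2Z,6E,8S,9S)-8-(TBS-oxy)-9-[3-(4-methoxybenzyloxy)prop-1-en-2-yl]-2-(TBS-oxymethyl)-6-methyltrideca-2,6-dien-12-yn-1-ol (C9 alcohol) | OC/C(CO[Si](C)(C)C(C)(C)C)=C/CC/C(C)=C/[C@H](O[Si](C)(C)C(C)(C)C)[C@H](C(=C)COCc1ccc(OC)cc1)CCC#C | intermediate
26 | (E)-alkenyl(dimethyl)alane at C11 with C9 O-dimethylaluminium alkoxide (formed in situ) | C[Al](C)OC/C(CO[Si](C)(C)C(C)(C)C)=C/CC/C(C)=C/[C@H](O[Si](C)(C)C(C)(C)C)[C@H](C(=C)COCc1ccc(OC)cc1)CC/C(C)=C/[Al](C)C | intermediate
27 | (2Z,6E,8S,9S,12E)-8-(TBS-oxy)-9-[3-(4-methoxybenzyloxy)prop-1-en-2-yl]-2-(TBS-oxymethyl)-6,12-dimethyltetradeca-2,6,12-triene-1,14-diol (C9,C10 diol) | OC/C(CO[Si](C)(C)C(C)(C)C)=C/CC/C(C)=C/[C@H](O[Si](C)(C)C(C)(C)C)[C@H](C(=C)COCc1ccc(OC)cc1)CC/C(C)=C/CO | intermediate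
28 | bis(methanesulfonate) of diol 27 (formed in situ) | CS(=O)(=O)OC/C(CO[Si](C)(C)C(C)(C)C)=C/CC/C(C)=C/[C@H](O[Si](C)(C)C(C)(C)C)[C@H](C(=C)COCc1ccc(OC)cc1)CC/C(C)=C/COS(C)(=O)=O | intermediate
29 | (2E,6E,8S,9S,12E)-1,14-dibromo-8-(TBS-oxy)-9-[3-(4-methoxybenzyloxy)prop-1-en-2-yl]-2-(TBS-oxymethyl)-6,12-dimethyltetradeca-2,6,12-triene (C9,C10 bis(allylic bromide), cembrane 1S,2S) | BrC/C(CO[Si](C)(C)C(C)(C)C)=C/CC/C(C)=C/[C@H](O[Si](C)(C)C(C)(C)C)[C@H](C(=C)COCc1ccc(OC)cc1)CC/C(C)=C/CBr | intermediate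
30 | (1S,2S,3E,7Z,11E)-2,19-bis(TBS-oxy)-16-(4-methoxybenzyloxy)cembra-3,7,11,15(17)-tetraene | C=C(COCc1ccc(OC)cc1)[C@@H]1CC/C(C)=C/CC/C(CO[Si](C)(C)C(C)(C)C)=C/CC/C(C)=C/[C@@H]1O[Si](C)(C)C(C)(C)C | intermediate
31 | (1S,2S,3E,7Z,11E)-16-(4-methoxybenzyloxy)cembra-3,7,11,15(17)-tetraene-2,19-diol | C=C(COCc1ccc(OC)cc1)[C@@H]1CC/C(C)=C/CC/C(CO)=C/CC/C(C)=C/[C@@H]1O | intermediate
32 | (1S,2S,3E,7Z,11E)-19-acetoxy-16-(4-methoxybenzyloxy)cembra-3,7,11,15(17)-tetraen-2-ol | C=C(COCc1ccc(OC)cc1)[C@@H]1CC/C(C)=C/CC/C(COC(C)=O)=C/CC/C(C)=C/[C@@H]1O | intermediate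
33 | (1S,2S,3E,7Z,11E)-19-acetoxycembra-3,7,11,15(17)-tetraene-2,16-diol | C=C(CO)[C@@H]1CC/C(C)=C/CC/C(COC(C)=O)=C/CC/C(C)=C/[C@@H]1O | intermediate
34 | (1S,2S,3E,7Z,11E)-19-acetoxy-2-hydroxycembra-3,7,11,15(17)-tetraen-16-al (formed in situ) | C=C(C=O)[C@@H]1CC/C(C)=C/CC/C(COC(C)=O)=C/CC/C(C)=C/[C@@H]1O | intermediate
35 | C16 lactol of 34, cis-fused 2-hydroxy-3-methylenetetrahydrofuran (formed in situ) | C=C1C(O)O[C@H]2/C=C(\C)CC/C=C(\COC(C)=O)CC/C=C(\C)CC[C@@H]12 | intermediate
36 | CNP0158848.2, (1S,2S,3E,7Z,11E)-19-acetoxycembra-3,7,11,15(17)-tetraen-16,2-olide | C=C1C(=O)O[C@H]2/C=C(\C)CC/C=C(\COC(C)=O)CC/C=C(\C)CC[C@@H]12 | target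

**Step count and weak points**

Total step count: 22. Longest linear sequence: 20 steps (steps 1–7, 9–11, 13–22, from geranyl acetate).

Steps most likely to fail:

1. Step 18. Syn/anti equilibration of the allylnickel termini may erode the C7=C8 and C11=C12 geometry, head-to-tail coupling may compete, and intermolecular coupling may give oligomers. The fallback forms the same C9–C10 bond by a sulfone-anion alkylation; it sets out from 25 and returns at 30. The C9 hydroxyl of 25 is silylated (TESCl, imidazole) to the triethylsilyl ether F1. Carboalumination and hydroxymethylation as in step 16 give the C10 allylic alcohol F2. MsCl/Et3N then LiBr gives the C10 allylic bromide F3, and sodium benzenesulfinate in DMF converts it into the C10 allylic phenyl sulfone F4. PPTS in MeOH at 0 °C removes the triethylsilyl group selectively to give the C9 alcohol F5, which is brominated (MsCl, Et3N; LiBr) to the sulfone bromide F6. Slow addition of F6 to KHMDS in THF at high dilution should alkylate the sulfone-stabilised C10 carbanion with the C9 allylic bromide and give the 14-membered cyclic sulfone F7. Palladium-catalysed reductive desulfonylation (Pd(dppp)Cl2, LiBHEt3, hydride to the less substituted allyl terminus C10) then gives 30.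

2. Step 14. The basic ylide may enolise the α-alkoxy ketone, which would epimerise C1 or eliminate the C2 silyloxy group. The fallback is a two-stage Peterson olefination through a non-basic organocerium addition; it sets out from 23 and returns at 24. TMSCH2MgCl/CeCl3 in THF at −78 °C adds to the ketone to give the β-hydroxysilane F8 (either carbinol epimer serves), and KH in THF eliminates trimethylsilanolate to give 24.

3. Step 16. Carboalumination may be incomplete or poorly regioselective on the polyoxygenated substrate, the Lewis-acidic aluminium reagents may attack the allylic ethers, and capture of the alkenylalane by formaldehyde may be inefficient. The fallback builds the trisubstituted alkene through a propargylic alcohol; it sets out from 25 and returns at 27. Double deprotonation of 25 (n-BuLi, THF, −78 °C) and addition of paraformaldehyde give the propargylic alcohol F9. Trans-hydroalumination with Red-Al (aluminium delivered to C12) and iodine quench give the (Z)-3-iodo allylic alcohol F10. Me2CuLi (excess, Et2O, 0 °C) replaces iodine by methyl with retention and gives diol 27.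

Further compounds
F1 | step 18 | C9 triethylsilyl ether of 25 | CC[Si](CC)(CC)OC/C(CO[Si](C)(C)C(C)(C)C)=C/CC/C(C)=C/[C@H](O[Si](C)(C)C(C)(C)C)[C@H](C(=C)COCc1ccc(OC)cc1)CCC#C
F2 | step 18 | C9-OTES C10 allylic alcohol (11E) | CC[Si](CC)(CC)OC/C(CO[Si](C)(C)C(C)(C)C)=C/CC/C(C)=C/[C@H](O[Si](C)(C)C(C)(C)C)[C@H](C(=C)COCc1ccc(OC)cc1)CC/C(C)=C/CO
F3 | step 18 | C9-OTES C10 allylic bromide | CC[Si](CC)(CC)OC/C(CO[Si](C)(C)C(C)(C)C)=C/CC/C(C)=C/[C@H](O[Si](C)(C)C(C)(C)C)[C@H](C(=C)COCc1ccc(OC)cc1)CC/C(C)=C/CBr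
F4 | step 18 | C9-OTES C10 allylic phenyl sulfone | CC[Si](CC)(CC)OC/C(CO[Si](C)(C)C(C)(C)C)=C/CC/C(C)=C/[C@H](O[Si](C)(C)C(C)(C)C)[C@H](C(=C)COCc1ccc(OC)cc1)CC/C(C)=C/CS(=O)(=O)c2ccccc2
F5 | step 18 | C9 alcohol C10 phenyl sulfone | OC/C(CO[Si](C)(C)C(C)(C)C)=C/CC/C(C)=C/[C@H](O[Si](C)(C)C(C)(C)C)[C@H](C(=C)COCc1ccc(OC)cc1)CC/C(C)=C/CS(=O)(=O)c2ccccc2
F6 | step 18 | C9 bromide C10 phenyl sulfone | BrC/C(CO[Si](C)(C)C(C)(C)C)=C/CC/C(C)=C/[C@H](O[Si](C)(C)C(C)(C)C)[C@H](C(=C)COCc1ccc(OC)cc1)CC/C(C)=C/CS(=O)(=O)c2ccccc2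
F7 | step 18 | 10-(phenylsulfonyl) derivative of macrocycle 30 (C10 epimers) | C=C(COCc1ccc(OC)cc1)[C@@H]1CC/C(C)=C/C(S(=O)(=O)c2ccccc2)C/C(CO[Si](C)(C)C(C)(C)C)=C/CC/C(C)=C/[C@@H]1O[Si](C)(C)C(C)(C)C
F8 | step 14 | C15 tertiary β-hydroxysilane from 23 (C15 epimers) | CC(C)(C)OC(=O)/C(CO[Si](C)(C)C(C)(C)C)=C/CC/C(C)=C/[C@H](O[Si](C)(C)C(C)(C)C)[C@H](C(O)(C[Si](C)(C)C)COCc1ccc(OC)cc1)CCC#C
F9 | step 16 | C10 propargylic alcohol (C9,C10 diol with C11≡C12) | OC/C(CO[Si](C)(C)C(C)(C)C)=C/CC/C(C)=C/[C@H](O[Si](C)(C)C(C)(C)C)[C@H](C(=C)COCc1ccc(OC)cc1)CCC#CCO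
F10 | step 16 | (11Z)-12-iodo C9,C10 diol | OC/C(CO[Si](C)(C)C(C)(C)C)=C/CC/C(C)=C/[C@H](O[Si](C)(C)C(C)(C)C)[C@H](C(=C)COCc1ccc(OC)cc1)CC/C(I)=C/CO
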